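Readings and results stem from a simulated flask from invented constants; noise was put on by code.

**The pitfall.** I began wary of the large number on a plateau: the equilibrium sits in the small remainder beside it.

in all of them: starting complex 20 mM
- gamma: incoming ligand 24 mM; leaving ligand 40 mM; run made earlier
- delta: incoming ligand 27 mM; leaving ligand 40 mM; run made earlier
- beta: incoming ligand 28 mM; leaving ligand 40 mM; run made earlier
- Thursday's: incoming ligand 20.0 mM; leaving ligand 40.0 mM; time 30 min
- Friday's: incoming ligand 30.0 mM; leaving ligand 40.0 mM; time 30 min
- Monday's: incoming ligand 40.0 mM; leaving ligand 40.0 mM; time 30 min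

| run | time / min | complex with one exchanged / % |
|---|---|---|
| gamma | 2.50 | 71 |
| gamma | 8.00 | 86 |
| gamma | 15.0 | 90 |
| gamma | 20.0 | 87 |
| gamma | 30.0 | 88 |
| delta | 6.00 | 88 |
| delta | 12.0 | 90 |
| delta | 20.0 | 92 |
| delta | 25.0 | 89 |
| delta | 30.0 | 89 |
| beta | 2.50 | 77 |
| beta | 8.00 | 89 |
| beta | 15.0 | 90 |
| beta | 20.0 | 92 |
| beta | 30.0 | 93 |

(readings scatter by 1.5 percentage points)

- the numbers in the tables scatter by 1.5 percentage points (one standard deviation)
- a reading or a percentage of complex with one exchanged counts all its forms, free or not

* complex with one exchanged at the end, in percent of the starting complex charged, for each flask in turn (Thursday's, Friday's, Monday's)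

**Plateau constant.** I counted in fractions of the starting complex charged: y for complex with one exchanged, r for the starting complex remaining, a for the incoming ligand charged. Leaving ligand then stands at its charge plus y, and incoming ligand at a minus y. The late readings averaged 88.3 % in the gamma run, 90.0 % in the delta run and 91.7 % in the beta run. These gave 68.9, 58.0 and 66.4. Their mean, 64.4, I called the plateau constant: y times leaving ligand, over remainder times incoming ligand left.

**Thursday's curve.** I took the first beta reading as a second-order rise without the way back, with starting complex the limiting reagent; it gave a rise constant of 0.671 min⁻¹. For Thursday's flask, charged equally, I took that constant as the slope at zero, in charge per minute, and my forward curve passed half the charge at 1.49 min. For its level, I set y to one in the large factors, which gave a remainder of 21.6 %. Correcting those factors with it gave y = 81.6 %. My forward curve met that level at 6.60 min, earlier than 30 min, so I expected Thursday's flask to end flat.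

**Richer charges.** The same correction gave first remainders of 9.31 % on Friday's flask and 4.66 % on Monday's, then levels of 93.1 % and 95.8 %.

**The forecast.** It said 81 %, 92.7 % and 95.8 %, on the ground “So 30 min should reach equilibrium”. Mine stood higher on Thursday's flask.

**The result.** The flasks gave 80.1 %, 91.7 % and 93.8 %, and the forecast held within its margin.

    starting complex + incoming ligand ⇌ leaving ligand + complex with one exchanged (K = 2.40, k = 1.35 M⁻¹ s⁻¹)
    complex with one exchanged + incoming ligand ⇌ leaving ligand + complex with two exchanged (K = 2.20, k = 0.461 M⁻¹ s⁻¹)
    crystals ⇌ complex with one exchanged, rate k3*(cs3 - [complex with one exchanged]) while solid is left; crystals form when [complex with one exchanged] > cs3 (solubility = 0.630 mM, k = 0.0683 s⁻¹)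

**Constant again.** Of Friday's 91.7 %, 88.6 % stood as crystals at 30.0 min, counted in the reading. Put back into the plateau constant, with one minus y taken as the remainder, Thursday's result gave 56.7, below the 64.4 read from the runs, and Monday's gave 41.9.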